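The meeting had one question: which of the two flasks, winter or spring, ends with the higher excess of L over J?

| flask | J | L | G | remark | time |
|---|---|---|---|---|---|
| eta | 0.20 M | 0.20 M | 0.30 M | run made earlier |  |
| alpha | 0.45 M | 0.45 M | 0.30 M | run made earlier |  |
| delta | 0.30 M | 0.30 M | 0.60 M | run made earlier |  |
| winter | 0.30 M | 0.30 M | 0.300 M |  | 2.0 h |
| spring | 0.30 M | 0.30 M | 0.300 M |  | 0.60 h |

- eta (time / min: L / %, J / %, Q / %): 6.00: 50.3, 31.3, 17.3; 20.0: 51.0, 17.7, 32.9; 30.0: 50.5, 11.4, 37.4; 50.0: 48.9, 7.3, 42.2; 80.0: 48.1, 4.2, 46.9
- alpha (time / min: L / %, J / %, Q / %): 6.00: 50.0, 34.9, 14.3; 20.0: 50.2, 24.6, 26.3; 30.0: 50.2, 22.0, 29.8; 50.0: 49.2, 21.0, 31.1; 80.0: 49.7, 19.1, 28.6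
- delta (time / min: L / %, J / %, Q / %): 6.00: 49.7, 23.4, 26.2; 20.0: 49.1, 9.1, 42.0; 30.0: 50.0, 3.8, 46.0; 50.0: 49.2, 2.1, 49.9; 80.0: 47.9, 0, 50.1

(scatter of a reading: 1 percentage point)

- G is single-handed; J and L are mirror images of each other, charged as a racemate, each of them at the stated concentration
- an excess is the difference of the two amounts in percent of their sum
- an excess is below zero if the other one leads
- the handed part of G does not stay in what it makes, so the products of the two hands are mirror images too

- the flask that ends with the higher excess of L over J among what is left of the two, or "neither" when 2 percentage points or less lies between them (winter / spring / neither)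
- excess of L over J among what is left of the two at the end, winter
- excess of L over J among what is left of the two at the end, spring

The first speaker pointed to the L columns: in the alpha run L reads 50.0% at the first reading and 49.7% at the last, so the meeting took L at its charge and reckoned the excess from how much J remains. The second speaker objected that J stalls too high. In alpha, G is the limiting reagent, and one G per J should stop J at 16.7%, yet the last two readings are 21.0% and 19.1%. The G charge minus the J consumed at the stall in alpha, the G shortfall, therefore reads about 0.0305 M from those two readings.

My own reckoning treats this small amount as a correction. I cut G's charge by the shortfall and run plain second-order kinetics with the rate constant from alpha's first reading, 16.3 L mol⁻¹ h⁻¹. For winter this estimate puts J at 0.0457 M, an excess of 73.6%. For spring it puts J at 0.0916 M, an excess of 53.2%, so my reckoning has winter ahead.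

The forecast also chose winter, with different numbers: 69% for winter and 56% for spring. It read the stall as a reaction that runs back, noting “though loss of G would fit similarly”.

Winter ends at 70.4% and spring at 53.5%, so winter leads. With the time and the other charges held, moving winter's G charge down to 0.281 M or up to 0.321 M shifts its excess by 5 points. The shortfall of 0.0305 M read in alpha is wider than that downward step of 0.0195 M, so in winter G of that size is not a small matter for the excess.

    G + L → E (k = 0.117 L mol⁻¹ h⁻¹)
    G + J → Q (k = 16.8 L mol⁻¹ h⁻¹)
    2 G → D (k = 1.59 L mol⁻¹ h⁻¹)

A neighbouring flask is spring with 0.51 M of G. The same shortfall and rate constant estimate J there at 0.0219 M, an excess of 86.4%; the computed flask gives 80.4%.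

The numbers in the tables were generated by integration on assumed constants.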